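Structural features

The target is a daucane sesquiterpenoid ester: a cyclopentane (ring A, C1–C5) trans-fused through the C1–C5 bond to a cycloheptane (ring B: C1, C5, C6, C7, C8, C9, C10), with a vanilloyl group on O6. It has five stereocentres (1R,4R,5S,6S,9S): the all-carbon quaternary C1 (angular methyl C15), the tertiary carbinol C4 (hydroxyl cis to C15, isopropyl trans), the fusion methine C5, the acyloxy carbon C6 and the allylic carbinol C9. C4, C5, C1 and C6 are contiguous, whereas C9 is separated from them by C10 and by the exocyclic C8=C14 methylene. In the chair-like ring B, O6 and O9 are both equatorial on the face opposite the axial C15, and H5 is anti to C15. The fragile parts are the allylic alcohol beside a 1,1-disubstituted alkene (acid), the tertiary alcohol (dehydration), the C4/C6 1,3-dioxygen pattern (retro-aldol or β-elimination whenever C6 is a carbonyl) and the phenolic benzoate (base, acyl transfer). The real difficulty is the quaternary C1 wedged against C5 and the fully substituted C4 on a five-membered ring, with a trans ring fusion and a remote C9. The key step exploits that C1 lies 1,5 to C5 through C2–C3–C4 and that C4 carries isopropyl and oxygen: ring A is the cyclopentene formed when an alkylidene carbene (carbene carbon = C5) made from a C4 isopropyl ketone inserts into the tertiary C1–H bond of a citronellol chain, which already supplies C15, C10, C9 and O9.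

Logic of the disconnections

31 is simplified by removing the two silyl groups (30) and cutting the C6–O acyl bond, which gives 26 and 29 (from 27). The phenolic ester is the most base-sensitive unit and is best introduced last; all earlier chemistry then runs on a non-aromatic core. The forward acylation must pick the secondary C6 hydroxyl (C9 is silylated, the tertiary C4 hydroxyl should be inert), and the final fluoride treatment must be buffered.

26 is cut at C6–C7. The 1,3-relationship between the C6 hydroxyl and the C8=C14 methylene is the retron of a type 2 carbonyl-ene reaction, which opens ring B to 25. A bicycle with two new stereocentres is traded for a cyclopentane with an isopropenyl carbinol side chain. The forward step must close a seven-membered ring with the metal-bound oxygen equatorial (6S) and tolerate the free C4 hydroxyl.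

25 is traced through 24 and 23 to 22 by functional-group changes only (C6 aldehyde from the primary alcohol, C4/C6 diol masked as an acetonide, O9 silylated). 22 is cut at C8–C9, through 21 and 20, to 17 and 18. C9 is too far from the ring stereocentres for substrate control, so the bond is made without control and the centre is set afterwards; this demands a reagent-controlled 1,2-reduction of an isopropenyl ketone.

17 goes back through 16 and 15 to 14. No carbon–carbon bond is cut; the gain is orthogonality (a fluoride-labile O9 silyl ether against an acid-labile acetonide), so that the citronellol oxygen can be oxidised while C6–OH and C4–OH are masked.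

14 is disconnected at the C4–O bond through 13 to 12. A tertiary alcohol cis to the C5 hydroxymethyl group is what hydroxyl-directed epoxidation of C3=C4 followed by hydride attack at C3 delivers. C4 becomes an alkene carbon; the C6 hydroxyl must steer the oxidant to its own face and hydride must attack only the less substituted carbon.

12 is cut at C5–C6 to 10 and 11 (retro-ene). One carbon on the less substituted end of a trisubstituted alkene is the pattern of a formaldehyde ene reaction, which also moves the alkene to C3=C4 where the previous step needs it. The forward step must bond at C5 on the face opposite the C10 arm and take hydrogen from C3, not from the isopropyl methine.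

10 is cut at C1–C5 and the C4=C5 bond is retraced to a carbonyl, giving 5 and the one-carbon reagent 6, whose carbon becomes C5. Ring A and the quaternary stereocentre vanish and an acyclic ketone with one tertiary stereocentre remains. The forward step must insert only into C1–H and with retention.

5 comes from 1 through 4 and 2 by silylation, anti-Markovnikov hydration of the trisubstituted alkene and oxidation. All carbons of 5, the C1 configuration and O9 come from 1.

Other disconnections considered

Alternative 1: The cut removes C7–C8 and C1–C10, so ring B would arise in one operation from the cyclopentenyl diene A1 (ring A with the C4 carbinol already set, a tetrasubstituted C1=C5 alkene and a C6=C7 vinyl group) and methyl 2-diazobut-3-enoate A2. In the forward step Rh2(S-DOSP)4 (a divalent rhodium prolinate) would turn A2 into a vinylcarbenoid that cyclopropanates the vinyl group (C7–C8), and a boat Cope rearrangement would then form C1–C10 and give the cycloheptadiene A3 (C8 ester, C5=C6, C8=C9).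
- In its favour: it is convergent, ring B and the quaternary C1 are made in one catalytic step, the ester is the future C14, and the two alkenes are handles for O6/H5 and O9.
- Against it: the Cope step must bond to a fully substituted alkene carbon. C1 must be set 1,3 to the existing C4 centre, so catalyst and substrate preferences can be matched or mismatched. The enoate still has to be converted into the transposed C9 carbinol and C8=C14 methylene, which raises a new stereochemical question at C9. Hydroboration of C5=C6 must come from the face that also carries the C4 isopropyl group. A1 needs its own asymmetric synthesis of a tertiary carbinol.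
- Comparison: on structure it is the better plan, because it addresses ring B and C1 together. On mechanism the chosen insertion is the more certain at C1, because it is stereospecific from a chiral-pool centre and has no matching problem. On step economy it is better for ring construction, but the adjustments at C8/C9/C14 and the preparation of A1 should bring the totals to roughly the same.

Alternative 2: The cut removes C1–C5 and C9–C10, so both rings would form at once from the 6-acetoxypyranone A4, reached by an Achmatowicz rearrangement of a furyl carbinol. Loss of acetate would give the 3-oxidopyrylium A5, which adds across the tethered 1,1-disubstituted alkene (three-atom tether C4–C3–C2) to give the oxygen-bridged tricyclic enone A6.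
- In its favour: it has the largest gain in complexity (both rings, C1, C5 and C9 in one step). The bridge delivers O9 with defined configuration. The C6 ketone, C7=C8 and the C14 acetate sit where a reductive cleavage with SmI2 (divalent samarium) could free the C9 alcohol, install H5 and unveil the C8=C14 methylene.
- Against it: the cycloaddition joins a fully substituted pyrylium carbon bearing the quaternary C4 to a disubstituted alkene carbon, creating three contiguous fully substituted carbons. Facial selection rests on a C4 centre whose two groups (silyloxy, isopropyl) are of similar size. After bridge cleavage C5 is set by protonation of an enolate, so the trans fusion is not assured. The C6 ketone must then be reduced to the equatorial alcohol against the bias of the axial C15.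
- Comparison: on structure it is the better plan, and for C9 it is the equal or the better (C9 comes from the key step; the chosen plan needs a separate reagent-controlled reduction). On mechanism the chosen plan is more secure at C1 and does not have to create the trans fusion by protonation. On step economy it should be better after the key step (few operations to the target), but A4 is longer to prepare, so the overall count is about equal.

Alternative 3: The cut removes C1–C15 and C5–C6, starting from the 3-substituted cyclopentenone A7, whose side chain already contains the (9S)-silyloxy isopropenyl unit. Copper-catalysed asymmetric 1,4-addition of trimethylaluminium A8 (copper thiophene-2-carboxylate, monovalent copper, with a chiral phosphoramidite) would create C1, and the aluminium enolate would be trapped at C5 by formaldehyde (11) to give the trans hydroxymethyl ketone A9.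
- In its favour: C5 lies α to a ketone, so the trans relationship can be reached by equilibration. This is better than the chosen plan, where C5 is fixed irreversibly. C9 is present from the start, so no oxidation/reduction detour is needed, which is also better. The C4 ketone is ready for isopropyl addition anti to the C5 substituent, which would give the required C4 configuration. The ring B closure is the same type 2 ene reaction, so that part is equal.
- Against it: enantioselective methyl addition to 3-substituted cyclopentenones to form quaternary centres is less dependable than with six-membered enones, so C1 may not emerge as a single isomer. The enolate/formaldehyde aldol competes with proton transfer and retro-aldol. Isopropyl addition to a hindered, enolisable β-alkoxy ketone may divert to reduction, enolisation or β-elimination.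
- Comparison: on structure the two plans are equal (same end game). On mechanism the chosen plan is more certain at C1, and the alternative is better at C5. On step economy the alternative is better by several steps.

Key step: step 4

Remark: locants follow the daucane numbering of the target; β is the face of ring A that carries the C1 methyl group (C15), α the face of the C10 arm.
Remark: O9 is carried as its tert-butyldiphenylsilyl ether instead of the tert-butyldimethylsilyl ether. It is a weaker donor and sturdier toward Me2AlCl and hydride, and it enlarges the C10 arm that must shield one face in step 5; the carbon skeletons of 5 and 10 are unchanged.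

Step 1
Reactants: 1 (S)-citronellol
Product: 2 tert-butyl{[(3S)-3,7-dimethyloct-6-en-1-yl]oxy}diphenylsilane
Conditions: TBDPSCl, imidazole, CH2Cl2, 0 °C → rt
Reagents that add atoms: tert-butyl(chloro)diphenylsilane, CC(C)(C)[Si](Cl)(c1ccccc1)c1ccccc1
Why: Imidazole-promoted silylation of a primary alcohol; the stereocentre is not involved.

Step 2
Reactants: 2 tert-butyl{[(3S)-3,7-dimethyloct-6-en-1-yl]oxy}diphenylsilane
Product: 4 (6S)-8-[(tert-butyldiphenylsilyl)oxy]-2,6-dimethyloctan-3-ol (both C3 epimers), via B-alkyl-9-borabicyclo[3.3.1]nonane 3 (not isolated)
Conditions: 9-BBN, THF, 65 °C; then NaOH, H2O2, 0 °C → rt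
Reagents that add atoms: hydrogen peroxide, OO
Why: Hydroboration–oxidation: boron adds to the less substituted carbon of the trisubstituted alkene and is replaced by OH with retention, giving the secondary alcohol next to the isopropyl group. The carbinol configuration is irrelevant because it is oxidised in step 3.

Step 3
Reactants: 4 (6S)-8-[(tert-butyldiphenylsilyl)oxy]-2,6-dimethyloctan-3-ol
Product: 5 (6S)-8-[(tert-butyldiphenylsilyl)oxy]-2,6-dimethyloctan-3-one
Conditions: Dess–Martin periodinane, CH2Cl2, rt
Reagents that add atoms: none
Why: Dess–Martin oxidation of a secondary alcohol; the methine stereocentre is γ to the carbonyl and cannot epimerise.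

Step 4
Reactants: 5 (6S)-8-[(tert-butyldiphenylsilyl)oxy]-2,6-dimethyloctan-3-one; 6 trimethylsilyldiazomethane
Product: 10 tert-butyl{2-[(1R)-1-methyl-3-(propan-2-yl)cyclopent-2-en-1-yl]ethoxy}diphenylsilane, via lithio(trimethylsilyl)diazomethane 7 (not isolated), via diazoalkene 8 (not isolated), via alkylidene carbene 9 (not isolated)
Conditions: 6, n-BuLi, THF, −78 °C; then 5, −78 °C → rt
Reagents that add atoms: none
Why: Lithiated 7 adds to the carbonyl of 5; the lithium alkoxide loses lithium trimethylsilanolate in a Peterson-type elimination to give diazoalkene 8, which expels N2 on warming and leaves alkylidene carbene 9 whose divalent carbon is C5. The singlet carbene inserts in a concerted three-centre process into the C1–H bond lying 1,5 to it, forming C1–C5 while C4=C5 remains as the ring alkene; the closest known reaction type is the alkylidene carbene 1,5 C–H insertion of ketone-derived carbenes generated with lithiated trimethylsilyldiazomethane. Ring A closes by this 1,5 insertion through a five-membered, cyclopentene-forming transition structure, the only one in which the carbene reaches a C–H bond without strain. C1 is controlled by the stereospecificity of the insertion: the new C–C bond replaces hydrogen with retention, so the (S) methine of 5 becomes the (R) quaternary centre of 10 (the descriptor changes only because the priorities change). The site selectivity that is needed is secured by the substrate: the isopropyl side offers only 1,3 and 1,4 C–H bonds, the chain side has the tertiary C1–H as its only 1,5 C–H bond, and the 1,6 C–H bonds of C10 and C15 would need the much slower six-membered mode. A 1,2-shift to an alkyne is disfavoured because C4 carries neither hydrogen nor aryl, and the silyl ether oxygen is too remote for ylide formation. Excess reagent at −78 °C counters enolisation of the α-branched ketone.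

Step 5
Reactants: 10 tert-butyl{2-[(1R)-1-methyl-3-(propan-2-yl)cyclopent-2-en-1-yl]ethoxy}diphenylsilane; 11 formaldehyde (as paraformaldehyde)
Product: 12 [(1R,5R)-5-{2-[(tert-butyldiphenylsilyl)oxy]ethyl}-5-methyl-2-(propan-2-yl)cyclopent-2-en-1-yl]methanol
Conditions: (CH2O)n, Me2AlCl (2 equiv), CH2Cl2, −78 °C → 0 °C
Reagents that add atoms: none
Why: Lewis acid-promoted carbonyl-ene reaction: the formaldehyde–aluminium complex bonds to the less substituted alkene carbon C5 and a ring hydrogen at C3 is transferred, which moves the alkene to C3=C4; the isopropyl methine is a poor hydrogen donor because its transfer geometry forces a methyl group into allylic strain. C5 is set by approach to the ring face opposite the bulky 2-silyloxyethyl arm on the adjacent quaternary C1, that is cis to the methyl group.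

Step 6
Reactants: 12 [(1R,5R)-5-{2-[(tert-butyldiphenylsilyl)oxy]ethyl}-5-methyl-2-(propan-2-yl)cyclopent-2-en-1-yl]methanol
Product: 13 3β,4β-epoxide of 12 (epoxide oxygen cis to the hydroxymethyl group)
Conditions: VO(acac)2 (5 mol %), t-BuOOH, CH2Cl2, 0 °C → rt
Reagents that add atoms: tert-butyl hydroperoxide, CC(C)(C)OO
Why: Hydroxyl-directed epoxidation of a homoallylic alcohol: the C6 hydroxyl binds the vanadium alkylperoxide and delivers oxygen to the face of C3=C4 that it occupies (β), against the steric preference. This sets C4.

Step 7
Reactants: 13 3β,4β-epoxide of 12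
Product: 14 (1R,2S,3R)-3-{2-[(tert-butyldiphenylsilyl)oxy]ethyl}-2-(hydroxymethyl)-3-methyl-1-(propan-2-yl)cyclopentan-1-ol
Conditions: LiEt3BH (3 equiv), THF, 0 °C → rt
Reagents that add atoms: none
Why: Hydride opening of a trisubstituted epoxide at the less substituted carbon C3 from the α face (SN2). The C4–O bond is untouched, so the tertiary alcohol keeps the β configuration from step 6.

Step 8
Reactants: 14 (1R,2S,3R)-3-{2-[(tert-butyldiphenylsilyl)oxy]ethyl}-2-(hydroxymethyl)-3-methyl-1-(propan-2-yl)cyclopentan-1-ol
Product: 15 acetonide of 14 (O6 and O4 bridged by C(CH3)2 in a cis-fused 1,3-dioxane)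
Conditions: Me2C(OMe)2, PPTS (cat.), CH2Cl2, rt
Reagents that add atoms: 2,2-dimethoxypropane, COC(C)(C)OC
Why: Acid-catalysed transketalisation joins the cis-disposed primary and tertiary hydroxyls in a six-membered acetonide, masking both through the organometallic and redox steps.

Step 9
Reactants: 15 acetonide of 14
Product: 16 C9 primary alcohol (15 without the silyl group)
Conditions: nBu4NF, THF, rt
Reagents that add atoms: none
Why: Fluoride cleavage of the silyl ether; the acetonide is inert to fluoride.

Step 10
Reactants: 16 C9 primary alcohol
Product: 17 C9 aldehyde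
Conditions: Dess–Martin periodinane, NaHCO3, CH2Cl2, 0 °C → rt
Reagents that add atoms: none
Why: Dess–Martin oxidation of a primary alcohol, buffered to protect the acetonide; the aldehyde has no epimerisable α-stereocentre (C10 is a CH2 on the quaternary C1).

Step 11
Reactants: 17 C9 aldehyde; 18 2-bromopropene
Product: 20 C9 allylic alcohols (both C9 epimers), via isopropenylmagnesium bromide 19 (not isolated)
Conditions: 18, Mg, THF, rt; then 17, −78 °C → 0 °C
Reagents that add atoms: none
Why: Grignard addition to the aldehyde forms C8–C9; no selectivity at C9 is expected or needed because both epimers converge in step 12.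

Step 12
Reactants: 20 C9 allylic alcohols
Product: 21 isopropenyl ketone (C9=O)
Conditions: Dess–Martin periodinane, NaHCO3, CH2Cl2, 0 °C
Reagents that add atoms: none
Why: Dess–Martin oxidation of the allylic alcohol erases the uncontrolled C9 centre and gives the enone needed for reagent-controlled reduction.

Step 13
Reactants: 21 isopropenyl ketone
Product: 22 (9S)-allylic alcohol
Conditions: (R)-2-methyl-CBS-oxazaborolidine (20 mol %), catecholborane, toluene, −78 °C
Reagents that add atoms: none
Why: Corey–Bakshi–Shibata reduction: the ketone binds the (R)-oxazaborolidine with the isopropenyl group as the large substituent and hydride goes to the face that gives the (9S) alcohol. Reagent control governs because the nearest stereocentre (C1) is β to the carbonyl, and catecholborane at low temperature gives 1,2-reduction only.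

Step 14
Reactants: 22 (9S)-allylic alcohol
Product: 23 (9S)-tert-butyldimethylsilyl ether of 22
Conditions: TBSCl, imidazole, DMAP (cat.), DMF, rt
Reagents that add atoms: tert-butyl(chloro)dimethylsilane, CC(C)(C)[Si](C)(C)Cl
Why: Silylation of the secondary allylic alcohol; this group should survive the mild acid of step 15 and the Lewis acid of step 17 and leave together with the phenol silyl ether in step 20.

Step 15
Reactants: 23 (9S)-tert-butyldimethylsilyl ether of 22
Product: 24 (1R,2S,3R)-3-{(2S)-2-[(tert-butyldimethylsilyl)oxy]-3-methylbut-3-en-1-yl}-2-(hydroxymethyl)-3-methyl-1-(propan-2-yl)cyclopentan-1-ol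
Conditions: PPTS (cat.), MeOH, rt
Reagents that add atoms: none
Why: Acid-catalysed transketalisation to methanol removes the strained 1,3-dioxane acetonide, which is much more labile than a secondary silyl ether.

Step 16
Reactants: 24 (1R,2S,3R)-3-{(2S)-2-[(tert-butyldimethylsilyl)oxy]-3-methylbut-3-en-1-yl}-2-(hydroxymethyl)-3-methyl-1-(propan-2-yl)cyclopentan-1-ol
Product: 25 C6 aldehyde of 24 (β-hydroxy aldehyde)
Conditions: Dess–Martin periodinane, NaHCO3, CH2Cl2, 0 °C
Reagents that add atoms: none
Why: Dess–Martin oxidation of the primary alcohol; the tertiary hydroxyl cannot be oxidised. The C5 configuration (formyl cis to OH and CH3, trans to the two larger groups) is also the thermodynamically preferred one, so enolisation would not erode it.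

Step 17
Reactants: 25 C6 aldehyde of 24
Product: 26 (3R,3aS,4S,7S,8aR)-7-[(tert-butyldimethylsilyl)oxy]-8a-methyl-6-methylidene-3-(propan-2-yl)decahydroazulene-3,4-diol
Conditions: Me2AlCl (2.5 equiv), CH2Cl2, −78 °C → −20 °C
Reagents that add atoms: none
Why: Type 2 intramolecular carbonyl-ene reaction: the terminal CH2 of the isopropenyl group (C7) bonds to the activated aldehyde carbon C6 and a methyl hydrogen moves to oxygen, which closes the seven-membered ring B and creates the C8=C14 methylene. C6 is set by a chair-like transition structure with the aluminium-bound oxygen and the C9 silyloxy group equatorial, away from the axial C15, giving the (6S) alcohol. The first equivalent of Lewis acid is consumed by the C4 hydroxyl as its aluminium alkoxide.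

Step 18
Reactants: 27 vanillic acid
Product: 29 4-[(tert-butyldimethylsilyl)oxy]-3-methoxybenzoic acid, via silyl ester 28 (not isolated)
Conditions: TBSCl (2.2 equiv), imidazole, DMF, rt; then AcOH/THF/H2O, rt
Reagents that add atoms: tert-butyl(chloro)dimethylsilane, CC(C)(C)[Si](C)(C)Cl
Why: Silylation of phenol and acid followed by selective hydrolysis of the much more labile silyl ester; the aryl silyl ether is stable to aqueous acetic acid.

Step 19
Reactants: 26 (3R,3aS,4S,7S,8aR)-7-[(tert-butyldimethylsilyl)oxy]-8a-methyl-6-methylidene-3-(propan-2-yl)decahydroazulene-3,4-diol; 29 4-[(tert-butyldimethylsilyl)oxy]-3-methoxybenzoic acid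
Product: 30 (3R,3aS,4S,7S,8aR)-7-[(tert-butyldimethylsilyl)oxy]-3-hydroxy-8a-methyl-6-methylidene-3-(propan-2-yl)decahydroazulen-4-yl 4-[(tert-butyldimethylsilyl)oxy]-3-methoxybenzoate
Conditions: EDC·HCl, DMAP, CH2Cl2, rt
Reagents that add atoms: none
Why: Steglich esterification: of the two free hydroxyls only the secondary, equatorial C6–OH is acylated, since the tertiary C4–OH is unreactive and O9 is masked. The C6–O bond is not broken, so the configuration is retained.

Step 20
Reactants: 30 bis-silylated ester
Product: 31 (3R,3aS,4S,7S,8aR)-3,7-dihydroxy-8a-methyl-6-methylidene-3-(propan-2-yl)decahydroazulen-4-yl 4-hydroxy-3-methoxybenzoate (target)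
Conditions: nBu4NF, AcOH, THF, 0 °C → rt
Reagents that add atoms: none
Why: Fluoride cleaves the aryl and the secondary alkyl silyl ether in one operation; the acetic acid buffer keeps the medium near neutral so the ester neither migrates nor hydrolyses.

Compound list

1 | (S)-citronellol, (3S)-3,7-dimethyloct-6-en-1-ol | C[C@@H](CCC=C(C)C)CCO | starting material
2 | tert-butyl{[(3S)-3,7-dimethyloct-6-en-1-yl]oxy}diphenylsilane | C[C@@H](CCC=C(C)C)CCO[Si](c1ccccc1)(c1ccccc1)C(C)(C)C | intermediate
3 | 9-{(6S)-8-[(tert-butyldiphenylsilyl)oxy]-2,6-dimethyloctan-3-yl}-9-borabicyclo[3.3.1]nonane (C3 epimers) | CC(C)C(CC[C@H](C)CCO[Si](c1ccccc1)(c1ccccc1)C(C)(C)C)B1C2CCCC1CCC2 | intermediate (not isolated)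
4 | (6S)-8-[(tert-butyldiphenylsilyl)oxy]-2,6-dimethyloctan-3-ol (C3 epimers) | CC(C)C(O)CC[C@H](C)CCO[Si](c1ccccc1)(c1ccccc1)C(C)(C)C | intermediate
5 | (6S)-8-[(tert-butyldiphenylsilyl)oxy]-2,6-dimethyloctan-3-one (key-step precursor) | CC(C)C(=O)CC[C@H](C)CCO[Si](c1ccccc1)(c1ccccc1)C(C)(C)C | intermediate
6 | trimethylsilyldiazomethane | C[Si](C)(C)C=[N+]=[N-] | starting material
7 | lithio(trimethylsilyl)diazomethane | [Li]C(=[N+]=[N-])[Si](C)(C)C | intermediate (not isolated)
8 | tert-butyl{[(3S)-6-(diazomethylidene)-3,7-dimethyloctyl]oxy}diphenylsilane (diazoalkene) | CC(C)C(=C=[N+]=[N-])CC[C@H](C)CCO[Si](c1ccccc1)(c1ccccc1)C(C)(C)C | intermediate (not isolated)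
9 | alkylidene carbene from 8 by loss of N2 (divalent carbon = C5) | CC(C)C(=[C])CC[C@H](C)CCO[Si](c1ccccc1)(c1ccccc1)C(C)(C)C | intermediate (not isolated)
10 | tert-butyl{2-[(1R)-1-methyl-3-(propan-2-yl)cyclopent-2-en-1-yl]ethoxy}diphenylsilane (key-step product) | CC(C)C1=C[C@](C)(CC1)CCO[Si](c1ccccc1)(c1ccccc1)C(C)(C)C | intermediate
11 | formaldehyde (used as paraformaldehyde) | C=O | starting material
12 | [(1R,5R)-5-{2-[(tert-butyldiphenylsilyl)oxy]ethyl}-5-methyl-2-(propan-2-yl)cyclopent-2-en-1-yl]methanol | OC[C@H]1C(C(C)C)=CC[C@]1(C)CCO[Si](c1ccccc1)(c1ccccc1)C(C)(C)C | intermediate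
13 | {3-[2-(tert-butyldiphenylsilyloxy)ethyl]-3-methyl-1-(propan-2-yl)-6-oxabicyclo[3.1.0]hexan-2-yl}methanol, epoxide oxygen cis to CH2OH and to the ring methyl group | OC[C@H]1[C@@]2(C(C)C)O[C@H]2C[C@]1(C)CCO[Si](c1ccccc1)(c1ccccc1)C(C)(C)C | intermediate
14 | (1R,2S,3R)-3-{2-[(tert-butyldiphenylsilyl)oxy]ethyl}-2-(hydroxymethyl)-3-methyl-1-(propan-2-yl)cyclopentan-1-ol | OC[C@H]1[C@](O)(C(C)C)CC[C@]1(C)CCO[Si](c1ccccc1)(c1ccccc1)C(C)(C)C | intermediate
15 | acetonide of 14 (O6 and O4 bridged by C(CH3)2, cis-fused 2,2-dimethyl-1,3-dioxane; silyl ether at O9) | CC1(C)OC[C@H]2[C@](O1)(C(C)C)CC[C@]2(C)CCO[Si](c1ccccc1)(c1ccccc1)C(C)(C)C | intermediate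
16 | C9 primary alcohol (15 with OH in place of the silyl ether) | CC1(C)OC[C@H]2[C@](O1)(C(C)C)CC[C@]2(C)CCO | intermediate
17 | C9 aldehyde of 16 | CC1(C)OC[C@H]2[C@](O1)(C(C)C)CC[C@]2(C)CC=O | intermediate
18 | 2-bromopropene | CC(Br)=C | starting material
19 | isopropenylmagnesium bromide | C=C(C)[Mg]Br | intermediate (not isolated)
20 | 3-methylbut-3-en-2-ol side chain on the acetonide core (both C9 epimers) | CC1(C)OC[C@H]2[C@](O1)(C(C)C)CC[C@]2(C)CC(O)C(C)=C | intermediate
21 | isopropenyl ketone (C9=O) on the acetonide core | CC1(C)OC[C@H]2[C@](O1)(C(C)C)CC[C@]2(C)CC(=O)C(C)=C | intermediate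
22 | (9S)-allylic alcohol, (2S)-3-methylbut-3-en-2-ol side chain on the acetonide core | CC1(C)OC[C@H]2[C@](O1)(C(C)C)CC[C@]2(C)C[C@H](O)C(C)=C | intermediate
23 | (9S)-tert-butyldimethylsilyl ether of 22 | CC1(C)OC[C@H]2[C@](O1)(C(C)C)CC[C@]2(C)C[C@H](O[Si](C)(C)C(C)(C)C)C(C)=C | intermediate
24 | (1R,2S,3R)-3-{(2S)-2-[(tert-butyldimethylsilyl)oxy]-3-methylbut-3-en-1-yl}-2-(hydroxymethyl)-3-methyl-1-(propan-2-yl)cyclopentan-1-ol | OC[C@H]1[C@](O)(C(C)C)CC[C@]1(C)C[C@H](O[Si](C)(C)C(C)(C)C)C(C)=C | intermediate
25 | C6 aldehyde of 24 (formyl group cis to the C4 hydroxyl and the C1 methyl) | O=C[C@H]1[C@](O)(C(C)C)CC[C@]1(C)C[C@H](O[Si](C)(C)C(C)(C)C)C(C)=C | intermediate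
26 | (3R,3aS,4S,7S,8aR)-7-[(tert-butyldimethylsilyl)oxy]-8a-methyl-6-methylidene-3-(propan-2-yl)decahydroazulene-3,4-diol | C=C1C[C@H](O)[C@@H]2[C@](C)(CC[C@@]2(O)C(C)C)C[C@@H]1O[Si](C)(C)C(C)(C)C | intermediate
27 | vanillic acid | COc1cc(C(=O)O)ccc1O | starting material
28 | tert-butyldimethylsilyl 4-[(tert-butyldimethylsilyl)oxy]-3-methoxybenzoate | COc1cc(C(=O)O[Si](C)(C)C(C)(C)C)ccc1O[Si](C)(C)C(C)(C)C | intermediate (not isolated)
29 | 4-[(tert-butyldimethylsilyl)oxy]-3-methoxybenzoic acid | COc1cc(C(=O)O)ccc1O[Si](C)(C)C(C)(C)C | intermediate
30 | (3R,3aS,4S,7S,8aR)-7-[(tert-butyldimethylsilyl)oxy]-3-hydroxy-8a-methyl-6-methylidene-3-(propan-2-yl)decahydroazulen-4-yl 4-[(tert-butyldimethylsilyl)oxy]-3-methoxybenzoate | C=C1C[C@H](OC(=O)c2ccc(O[Si](C)(C)C(C)(C)C)c(OC)c2)[C@@H]2[C@](C)(CC[C@@]2(O)C(C)C)C[C@@H]1O[Si](C)(C)C(C)(C)C | intermediate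
31 | (3R,3aS,4S,7S,8aR)-3,7-dihydroxy-8a-methyl-6-methylidene-3-(propan-2-yl)decahydroazulen-4-yl 4-hydroxy-3-methoxybenzoate | C=C1C[C@H](OC(=O)c2ccc(O)c(OC)c2)[C@@H]2[C@](C)(CC[C@@]2(O)C(C)C)C[C@@H]1O | target

Step count and least certain steps

Total: 20 steps. Longest linear sequence: 19 steps (steps 1–17, 19 and 20 from 1); step 18 is a one-step branch from 27.

Step 4 (key step). The basic lithiated reagent may enolise the hindered α-branched ketone instead of adding to it, or the carbene may divert to 1,2-alkyl shift if insertion is slow; both would lower conversion to the ring. Fallback, from 5 back to 10: Wittig chloromethylenation of 5 [(chloromethyl)triphenylphosphonium chloride, KN(SiMe3)2, THF] should give the chloroalkene tert-butyl{[(3S)-6-(chloromethylidene)-3,7-dimethyloctyl]oxy}diphenylsilane F1. α-Elimination of F1 with KN(SiMe3)2 in ether generates the same alkylidene carbene without a carbonyl addition, and it closes to 10.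

Step 5. The weakest stereochemical point is facial discrimination: the methyl group and the silyloxyethyl arm on C1 differ only moderately in size, so attack on the wrong face of C5 may compete. Hydrogen abstraction from the isopropyl methine and chloride capture of the cationic intermediate are further possible diversions. Fallback, from 10 back to 12: an ene reaction of 10 with the bulkier enophile diethyl oxomalonate (SnCl4 cat., CH2Cl2, 0 °C), which should respond more strongly to the steric difference, gives the hydroxymalonate ene adduct F2. Saponification (KOH) and oxidative bisdecarboxylation (NaIO4) give the cyclopentenecarboxylic acid F3, and LiAlH4 reduction returns 12.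

Step 13. Face discrimination by the oxazaborolidine may be reduced because the CH2 group on the quaternary C1 is not much smaller than the isopropenyl group; conjugate reduction is a lesser concern. Fallback, from 17 back to 22: asymmetric Nozaki–Hiyama–Kishi coupling of 17 with 18 (CrCl2 with a chiral sulfonamide ligand, NiCl2 as co-catalyst, Mn powder as reductant) forms C8–C9 and sets C9 in the bond-forming step, bypassing 19–21. This fallback makes no compound outside the list (F0).

Step 16. Dehydration or retro-aldol cleavage of the β-hydroxy aldehyde during oxidation or handling may erode material, because the tertiary C4 hydroxyl is β to the new carbonyl. Fallback, from 24 back to 26: silylation of both hydroxyls (Me3SiOTf, Et3N) gives the bis(trimethylsilyl) ether F4. Swern oxidation converts the primary silyl ether directly into the C4-silyloxy aldehyde F5, the ene closure of step 17 then gives the C4-silylated bicyclic alcohol F6, and K2CO3 in MeOH removes the tertiary trimethylsilyl group to return 26.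

Step 17. Closure through the transition structure with an axial oxygen would give the 6β epimer. The ene reaction may also be slowed by the inductive effect of the allylic silyloxy group, which would leave time for chloride capture. Fallback, from 25 back to 30: if the closure of 25 delivers mainly the 6β-alcohol F7, then F7 is esterified with 29 under Mitsunobu conditions (PPh3, diisopropyl azodicarboxylate) with inversion at C6, which gives 30 directly and replaces step 19.

Further compounds

F1 | step 4 | tert-butyl{[(3S)-6-(chloromethylidene)-3,7-dimethyloctyl]oxy}diphenylsilane (E/Z mixture) | CC(C)C(=CCl)CC[C@H](C)CCO[Si](c1ccccc1)(c1ccccc1)C(C)(C)C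
F2 | step 5 | diethyl 2-hydroxy-2-[(1R,5R)-5-{2-[(tert-butyldiphenylsilyl)oxy]ethyl}-5-methyl-2-(propan-2-yl)cyclopent-2-en-1-yl]propanedioate (ring configuration as in 12) | CCOC(=O)C(O)(C(=O)OCC)[C@H]1C(C(C)C)=CC[C@]1(C)CCO[Si](c1ccccc1)(c1ccccc1)C(C)(C)C
F3 | step 5 | 5-{2-[(tert-butyldiphenylsilyl)oxy]ethyl}-5-methyl-2-(propan-2-yl)cyclopent-2-ene-1-carboxylic acid (carboxyl cis to the ring methyl, as CH2OH in 12) | OC(=O)[C@H]1C(C(C)C)=CC[C@]1(C)CCO[Si](c1ccccc1)(c1ccccc1)C(C)(C)C
F0 | step 13 | none | none
F4 | step 16 | bis(trimethylsilyl) ether of 24 (O6 and O4) | C[Si](C)(C)OC[C@H]1[C@](O[Si](C)(C)C)(C(C)C)CC[C@]1(C)C[C@H](O[Si](C)(C)C(C)(C)C)C(C)=C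
F5 | step 16 | C6 aldehyde with C4 trimethylsilyl ether | O=C[C@H]1[C@](O[Si](C)(C)C)(C(C)C)CC[C@]1(C)C[C@H](O[Si](C)(C)C(C)(C)C)C(C)=C
F6 | step 16 | 26 with a trimethylsilyl ether at the C4 oxygen | C=C1C[C@H](O)[C@@H]2[C@](C)(CC[C@@]2(O[Si](C)(C)C)C(C)C)C[C@@H]1O[Si](C)(C)C(C)(C)C
F7 | step 17 | C6 epimer of 26 (6β, axial hydroxyl) | C=C1C[C@@H](O)[C@@H]2[C@](C)(CC[C@@]2(O)C(C)C)C[C@@H]1O[Si](C)(C)C(C)(C)C
A1 | alternative 1 | triethyl{[(1R)-2-ethenyl-3-methyl-1-(propan-2-yl)cyclopent-2-en-1-yl]oxy}silane | C=CC1=C(C)CC[C@@]1(O[Si](CC)(CC)CC)C(C)C
A2 | alternative 1 | methyl 2-diazobut-3-enoate | C=CC(=[N+]=[N-])C(=O)OC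
A3 | alternative 1 | bicyclic cycloheptadiene with C8 methyl ester, C8=C9 and C5=C6 alkenes, C4 triethylsilyl ether | C1=C(C(=O)OC)CC=C2[C@](C)(CC[C@@]2(O[Si](CC)(CC)CC)C(C)C)C1
A4 | alternative 2 | 6-acetoxy-5-(acetoxymethyl)-2H-pyran-3(6H)-one carrying the C4 silyloxy tether at C2 | CC(=O)OCC1=CC(=O)C(OC1OC(C)=O)[C@](O[Si](CC)(CC)CC)(C(C)C)CCC(C)=C
A5 | alternative 2 | 3-oxidopyrylium derived from A4 | [O-]c1cc(COC(C)=O)c[o+]c1[C@](O[Si](CC)(CC)CC)(C(C)C)CCC(C)=C
A6 | alternative 2 | oxygen-bridged tricyclic enone (C5–O–C9 bridge, C14 acetate) | CC(=O)OCC1=CC(=O)[C@]23[C@](C)(CC[C@@]2(O[Si](CC)(CC)CC)C(C)C)C[C@@H]1O3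
A7 | alternative 3 | 3-{(2S)-2-[(tert-butyldimethylsilyl)oxy]-3-methylbut-3-en-1-yl}cyclopent-2-en-1-one | O=C1C=C(CC1)C[C@H](O[Si](C)(C)C(C)(C)C)C(C)=C
A8 | alternative 3 | trimethylaluminium | C[Al](C)C
A9 | alternative 3 | trans 2-(hydroxymethyl)-3-methyl-3-alkylcyclopentanone | OC[C@@H]1[C@](C)(CCC1=O)C[C@H](O[Si](C)(C)C(C)(C)C)C(C)=C
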